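## Retrosynthetic overview

1. The C8–CH2–C5 bridge between rings B and A is cut last. This gives the ring B/C chromanone, armed at C8 as a Mannich base (o-quinone methide source), and the ring A ketone, whose R centre is bought with (R)-2-methylbutanoic acid.
2. The plan rests on one feature of ring B. The ether oxygen O1 on C8a is para to the C6 methyl and must be distinguished from the phenolic oxygens on C5 and C7; closing ring C on a free acylated methylphloroglucinol leaves the 6-methyl/8-methyl outcome open.
3. Ring C is therefore made first, as a dihydropyranone that already contains O1–C8a=C4a–C4(=O). Ring B is then annulated onto its C=C bond by a Diels–Alder reaction (cuts C4a–C5 and C8–C8a).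
4. The dienophile is the 5-phenylsulfinyl dihydropyranone, an alkyne equivalent made from mesityl oxide. The diene is the bis(silyloxy) ketene acetal of methyl 2-methylacetoacetate, which brings C5–C8, both phenol oxygens and the C6 methyl.
5. Ring order is C, then B. Ring A is bought as 2,4,6-trihydroxytoluene and is only acylated and 4-O-methylated.

Key step: step 6

Remark on the chemistry: (R)-2-methylbutanoic acid of high enantiomeric purity is assumed to be purchasable, and sulfoxide 6 is used racemic at sulfur because every stereocentre created in step 6 is erased on aromatisation.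

## Route

Step 1
Reactants: 1 mesityl oxide (4-methylpent-3-en-2-one)
Product: 3 2,2-dimethyl-2,3-dihydro-4H-pyran-4-one, via hydroxymethylene ketone 2 (not isolated)
Conditions: HCO2Et, NaOMe, Et2O, 0 °C → rt; then 2 M H2SO4, rt
Reagents that add atoms: ethyl formate, CCOC=O
Why: Crossed Claisen formylation at the α′-methyl group gives the conjugated, least hindered β-ketoaldehyde enolate as the sink of the reversible condensation, and on acidification the Z-enol oxygen of 2 closes on the β,β-dimethyl enone carbon by 6-endo-trig oxa-Michael addition, a known entry to 2,3-dihydro-4-pyranones.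

Step 2
Reactants: 3 2,2-dimethyl-2,3-dihydro-4H-pyran-4-one
Product: 5 2,2-dimethyl-5-(phenylthio)-2,3-dihydro-4H-pyran-4-one, via chloro sulfide adduct 4 (not isolated)
Conditions: PhSH, NCS, CH2Cl2, 0 °C (forms PhSCl); add 3, 0 °C → rt; then Et3N, 0 °C
Reagents that add atoms: thiophenol (delivered as PhSCl), Sc1ccccc1
Why: C5 is the nucleophilic β-carbon of the ring enol ether, so electrophilic sulfenylation by PhSCl adds across C5=C6 and Et3N removes HCl from 4 by E1cB elimination, which places sulfur on C5, whereas enolate sulfenylation would have attacked C3.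

Step 3
Reactants: 5 2,2-dimethyl-5-(phenylthio)-2,3-dihydro-4H-pyran-4-one
Product: 6 2,2-dimethyl-5-(phenylsulfinyl)-2,3-dihydro-4H-pyran-4-one (racemic at sulfur)
Conditions: mCPBA (1.0 equiv), CH2Cl2, −78 → 0 °C
Reagents that add atoms: mCPBA, OOC(=O)c1cccc(Cl)c1
Why: Sulfide-to-sulfoxide oxidation with one equivalent of peracid at low temperature is chemoselective, since the acceptor-substituted C5=C6 bond resists epoxidation and the vinylic sulfoxide has no β-hydrogen through which it could eliminate.

Step 4
Reactants: 7 methyl 2-methyl-3-oxobutanoate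
Product: 8 methyl 2-methyl-3-(trimethylsilyloxy)but-2-enoate (E/Z mixture)
Conditions: Me3SiCl, Et3N, toluene, rt
Reagents that add atoms: chlorotrimethylsilane, C[Si](C)(C)Cl
Why: Soft enolisation and O-silylation of a β-keto ester (silyl enol ether formation) is routine for 2-alkyl acetoacetates.

Step 5
Reactants: 8 methyl 2-methyl-3-(trimethylsilyloxy)but-2-enoate
Product: 9 1-methoxy-2-methyl-1,3-bis(trimethylsilyloxy)buta-1,3-diene (either double-bond isomer)
Conditions: LiN(iPr)2, THF, −78 °C; Me3SiCl, −78 °C → rt; non-aqueous work-up
Reagents that add atoms: chlorotrimethylsilane, C[Si](C)(C)Cl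
Why: Kinetic γ-deprotonation at the C4 methyl group gives the extended ester enolate, whose O-silylation is the standard second stage in preparing 1,3-bis(silyloxy)-1-alkoxybutadienes.

Step 6
Reactants: 6 2,2-dimethyl-5-(phenylsulfinyl)-2,3-dihydro-4H-pyran-4-one; 9 1-methoxy-2-methyl-1,3-bis(trimethylsilyloxy)buta-1,3-diene
Product: 12 5,7-dihydroxy-2,2,6-trimethylchroman-4-one, via cis-fused cycloadduct 10 (not isolated), via dihydroarene ketal 11 (not isolated)
Conditions: 9 (2 equiv), toluene, 0 °C → rt, then 80 °C; then 1 M HCl, THF, rt
Reagents that add atoms: none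
Why: The electron-rich diene 9 adds to the C5=C6 bond of 6 in a normal-electron-demand [4+2] cycloaddition (at the polar extreme a Mukaiyama–Michael attack followed by closure of the α-sulfinyl enolate carbon onto the ketene-acetal carbon), its CH2 terminus bonding to pyranone C6 (bond C8–C8a) and its acetal carbon to pyranone C5 (bond C4a–C5). Ring B is the only ring closed, as a six-membered carbocycle formed by intermolecular [4+2] annulation onto the intact ring C. The closest known reaction type is the use of α-sulfinyl enones, sulfinylquinones and 3-acceptor-substituted chromones as alkyne-equivalent dienophiles toward 1-alkoxy-3-silyloxy and 1,1,3-trioxygenated butadienes, with sulfenic acid loss leading to phenols. Suprafacial addition places sulfur on C4a and hydrogen on C8a cis in 10, which is the geometry required for thermal syn-elimination of PhSOH through the only available β-hydrogen, and the centres at C4a, C5, C8a and sulfur are transient and need no control because all vanish on aromatisation. On acidic work-up of 11 the silyl ethers are cleaved, the C5 hemiketal expels MeOH and the resulting dienone tautomerises through C8–H to the resorcinol 12, whose 5-OH is chelated to C4=O. The one selectivity needed is regiochemical, and it is secured by matched polarity, since the largest HOMO coefficient of 9 lies on the unsubstituted terminus and the largest LUMO coefficient of 6 lies on C6 (β to both ketone and sulfinyl group), so the methyl group can only arrive at C6, para to the pre-existing O1.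

Step 7
Reactants: 12 5,7-dihydroxy-2,2,6-trimethylchroman-4-one
Product: 13 8-[(dimethylamino)methyl]-5,7-dihydroxy-2,2,6-trimethylchroman-4-one
Conditions: HCHO (37% aq), Me2NH (40% aq, excess), EtOH, 0 °C → rt
Reagents that add atoms: formaldehyde, C=O; dimethylamine, CNC
Why: In this phenolic Mannich reaction the iminium ion attacks C8, the only unsubstituted carbon of the phloroglucinol-type ring B, far faster than the chelated and poorly enolisable C4 ketone could react at C3.

Step 8
Reactants: 14 (R)-2-methylbutanoic acid
Product: 15 (R)-2-methylbutanoyl chloride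
Conditions: (COCl)2, DMF (cat.), CH2Cl2, 0 °C → rt; careful concentration
Reagents that add atoms: oxalyl chloride, ClC(=O)C(=O)Cl
Why: Acid chloride formation through the chloroiminium catalyst runs without any amine base, so no ketene is formed and the α-stereocentre keeps its R configuration.

Step 9
Reactants: 15 (R)-2-methylbutanoyl chloride; 16 2,4,6-trihydroxytoluene
Product: 17 (R)-2-methyl-1-(2,4,6-trihydroxy-3-methylphenyl)butan-1-one
Conditions: AlCl3 (3.5 equiv), CH2Cl2/PhNO2, 0 °C → rt; 1 M HCl quench
Reagents that add atoms: none
Why: Friedel–Crafts C-acylation takes one of the two equivalent free ring positions and stops at the monoketone because the aluminium-chelated product is deactivated, while the stereocentre brought in by 15 should persist because the chelated, di-ortho-substituted aryl ketone enolises only with difficulty.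

Step 10
Reactants: 17 (R)-2-methyl-1-(2,4,6-trihydroxy-3-methylphenyl)butan-1-one
Product: 18 (R)-1-(2,6-dihydroxy-4-methoxy-3-methylphenyl)-2-methylbutan-1-one
Conditions: Me2SO4 (1.0 equiv), K2CO3 (1.0 equiv), acetone, rt → 40 °C
Reagents that add atoms: dimethyl sulfate, COS(=O)(=O)OC
Why: Williamson-type O-methylation with one equivalent of base should select the 4-OH, which is para to the acyl group, the most acidic, and the only hydroxyl that does not flank and hydrogen-bond to the carbonyl.

Step 11
Reactants: 13 8-[(dimethylamino)methyl]-5,7-dihydroxy-2,2,6-trimethylchroman-4-one; 18 (R)-1-(2,6-dihydroxy-4-methoxy-3-methylphenyl)-2-methylbutan-1-one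
Product: 20 (R)-1-{2,6-dihydroxy-4-methoxy-3-methyl-5-[(5,7-dihydroxy-2,2,6-trimethyl-4-oxochroman-8-yl)methyl]phenyl}-2-methylbutan-1-one (target), via o-quinone methide 19 (not isolated)
Conditions: 18 (1.2 equiv), 1,4-dioxane, 100 °C, slow N2 purge to carry off Me2NH
Reagents that add atoms: none
Why: Thermal retro-Michael loss of Me2NH from the ortho-hydroxybenzylamine gives o-quinone methide 19, which is trapped by C5 of ring A, the only free nucleophilic carbon of 18, in a Michael-type Friedel–Crafts alkylation followed by rearomatisation, and the near-neutral medium leaves the R stereocentre and ring C untouched.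

## Compound list

| No. | Name | SMILES | Role |
|---|---|---|---|
| 1 | mesityl oxide | CC(C)=CC(C)=O | starting material |
| 2 | (1Z)-1-hydroxy-5-methylhexa-1,4-dien-3-one (first formed as its sodium salt) | CC(C)=CC(=O)/C=C\O | intermediate |
| 3 | 2,2-dimethyl-2,3-dihydro-4H-pyran-4-one | CC1(C)CC(=O)C=CO1 | intermediate |
| 4 | 6-chloro-2,2-dimethyl-5-(phenylthio)tetrahydro-4H-pyran-4-one (racemic, relative configuration immaterial) | CC1(C)CC(=O)C(Sc2ccccc2)C(Cl)O1 | intermediate |
| 5 | 2,2-dimethyl-5-(phenylthio)-2,3-dihydro-4H-pyran-4-one | CC1(C)CC(=O)C(=CO1)Sc1ccccc1 | intermediate |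
| 6 | 2,2-dimethyl-5-(phenylsulfinyl)-2,3-dihydro-4H-pyran-4-one (racemic at sulfur) | CC1(C)CC(=O)C(=CO1)S(=O)c1ccccc1 | intermediate |
| 7 | methyl 2-methyl-3-oxobutanoate (racemic, labile centre) | COC(=O)C(C)C(C)=O | starting material |
| 8 | methyl 2-methyl-3-(trimethylsilyloxy)but-2-enoate (E/Z mixture) | COC(=O)C(C)=C(C)O[Si](C)(C)C | intermediate |
| 9 | 1-methoxy-2-methyl-1,3-bis(trimethylsilyloxy)buta-1,3-diene | COC(O[Si](C)(C)C)=C(C)C(=C)O[Si](C)(C)C | intermediate |
| 10 | 5-methoxy-2,2,6-trimethyl-4a-(phenylsulfinyl)-5,7-bis(trimethylsilyloxy)-2,3,4a,5,8,8a-hexahydro-4H-chromen-4-one (racemic; S on C4a and H on C8a cis, relative configuration shown; mixture at C5 and sulfur) | CC1(C)CC(=O)[C@]2(S(=O)c3ccccc3)[C@H](O1)CC(O[Si](C)(C)C)=C(C)C2(OC)O[Si](C)(C)C | intermediate |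
| 11 | 5-methoxy-2,2,6-trimethyl-5,7-bis(trimethylsilyloxy)-2,3,5,8-tetrahydro-4H-chromen-4-one (racemic) | CC1(C)CC(=O)C2=C(O1)CC(O[Si](C)(C)C)=C(C)C2(OC)O[Si](C)(C)C | intermediate |
| 12 | 5,7-dihydroxy-2,2,6-trimethylchroman-4-one | Cc1c(O)cc2OC(C)(C)CC(=O)c2c1O | intermediate |
| 13 | 8-[(dimethylamino)methyl]-5,7-dihydroxy-2,2,6-trimethylchroman-4-one | CN(C)Cc1c(O)c(C)c(O)c2c1OC(C)(C)CC2=O | intermediate |
| 14 | (R)-2-methylbutanoic acid | CC[C@@H](C)C(=O)O | starting material |
| 15 | (R)-2-methylbutanoyl chloride | CC[C@@H](C)C(=O)Cl | intermediate |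
| 16 | 2,4,6-trihydroxytoluene | Cc1c(O)cc(O)cc1O | starting material |
| 17 | (R)-2-methyl-1-(2,4,6-trihydroxy-3-methylphenyl)butan-1-one | CC[C@@H](C)C(=O)c1c(O)c(C)c(O)cc1O | intermediate |
| 18 | (R)-1-(2,6-dihydroxy-4-methoxy-3-methylphenyl)-2-methylbutan-1-one | CC[C@@H](C)C(=O)c1c(O)c(C)c(OC)cc1O | intermediate |
| 19 | 5-hydroxy-2,2,6-trimethyl-8-methylidene-2,3-dihydro-4H-chromene-4,7(8H)-dione (o-quinone methide) | C=C1C(=O)C(C)=C(O)C2=C1OC(C)(C)CC2=O | intermediate |
| 20 | (R)-1-{2,6-dihydroxy-4-methoxy-3-methyl-5-[(5,7-dihydroxy-2,2,6-trimethyl-4-oxochroman-8-yl)methyl]phenyl}-2-methylbutan-1-one (CNP0303209.1) | CC[C@@H](C)C(=O)c1c(O)c(C)c(OC)c(Cc2c(O)c(C)c(O)c3c2OC(C)(C)CC3=O)c1O | target |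

## Step count and risks

Total step count: 11.
Longest linear sequence: 6 steps (1, 2, 3, 6, 7, 11). The diene branch (4, 5) joins at step 6 and the ring A branch (8, 9, 10) joins at step 11.

**Risk 1, step 6.**
- The donor oxygen O1 lowers the electrophilicity of C6, so cycloaddition may be slower than hydrolysis or protodesilylation of the diene.
- If bond formation becomes stepwise, β-elimination of O1 (opening of ring C) may overtake closure of the second bond.
- The released sulfenic acid also consumes diene.

The fallback sets out from 16 and comes back at 12, and it gives up the benzannulation for the classical acylation–cyclisation.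
- Compound 16 would be heated with 3-methylbut-2-enoic acid in P2O5/MeSO3H at about 70 °C.
- Friedel–Crafts acylation gives 3-methyl-1-(2,4,6-trihydroxy-3-methylphenyl)but-2-en-1-one F1, which cyclises in the same medium by oxa-Michael addition.
- Closure through the hydroxyl next to the free ring carbon gives 12. Closure through the hydroxyl next to the methyl group gives 5,7-dihydroxy-2,2,8-trimethylchroman-4-one F2.
- The two isomers would be separated by chromatography. F2 can be returned to the acid medium, where reopening to F1 re-equilibrates it.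
- The price is loss of the built-in regiocontrol.

**Risk 2, step 11.**
- Amine loss may be slow.
- The methylene unit may be exchanged between the two phenols by ipso attack and retro-Mannich cleavage, leading to symmetrical coupling.
- The quinone methide may trap itself.
- Amine retained in the hot solution could promote opening and isomeric reclosure of ring C.

The fallback sets out from 18 and comes back at 20. Compound 12 is used directly as the partner, so step 7 is dropped. Donor and acceptor roles are reversed, and thermolysis is replaced by ionic activation at room temperature.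
- Compound 18 is aminomethylated at C5 (HCHO, Me2NH, EtOH) to (R)-1-{5-[(dimethylamino)methyl]-2,6-dihydroxy-4-methoxy-3-methylphenyl}-2-methylbutan-1-one F3.
- F3 is quaternised with MeI in acetone to the benzyltrimethylammonium iodide F4.
- With K2CO3 in DMF at rt, F4 loses trimethylamine to give the ring A o-quinone methide F5.
- F5 is captured by C8 of the phenoxide of 12 to give 20.

**Risk 3, step 10.**
- Methylation may run on to the 2- or 6-hydroxyl.
- The ambident phenoxide may be C-methylated at C5.

The fallback sets out from 16 and 15 and comes back at 18, replacing steps 9 and 10. Selective methylation is exchanged for chelation-directed demethylation.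
- Compound 16 is exhaustively methylated (Me2SO4, K2CO3, acetone, reflux) to 2,4,6-trimethoxytoluene F6.
- F6 is acylated with 15 under mild Friedel–Crafts conditions (SnCl4, CH2Cl2, −10 °C) to (R)-2-methyl-1-(2,4,6-trimethoxy-3-methylphenyl)butan-1-one F7.
- Excess BCl3 (CH2Cl2, −78 °C → rt) bound to the carbonyl oxygen cleaves in turn the two methyl ethers ortho to the ketone and spares the remote 4-OMe, which gives 18.

## Further compounds

F1 | step 6 | 3-methyl-1-(2,4,6-trihydroxy-3-methylphenyl)but-2-en-1-one | CC(C)=CC(=O)c1c(O)c(C)c(O)cc1O
F2 | step 6 | 5,7-dihydroxy-2,2,8-trimethylchroman-4-one | Cc1c(O)cc(O)c2c1OC(C)(C)CC2=O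
F3 | step 11 | (R)-1-{5-[(dimethylamino)methyl]-2,6-dihydroxy-4-methoxy-3-methylphenyl}-2-methylbutan-1-one | CC[C@@H](C)C(=O)c1c(O)c(C)c(OC)c(CN(C)C)c1O
F4 | step 11 | {2,4-dihydroxy-6-methoxy-5-methyl-3-[(R)-2-methylbutanoyl]benzyl}trimethylammonium iodide | CC[C@@H](C)C(=O)c1c(O)c(C)c(OC)c(C[N+](C)(C)C)c1O.[I-]
F5 | step 11 | 3-hydroxy-5-methoxy-4-methyl-6-methylidene-2-[(R)-2-methylbutanoyl]cyclohexa-2,4-dien-1-one (ring A o-quinone methide) | CC[C@@H](C)C(=O)C1=C(O)C(C)=C(OC)C(=C)C1=O
F6 | step 10 | 2,4,6-trimethoxytoluene | COc1cc(OC)c(C)c(OC)c1
F7 | step 10 | (R)-2-methyl-1-(2,4,6-trimethoxy-3-methylphenyl)butan-1-one | CC[C@@H](C)C(=O)c1c(OC)c(C)c(OC)cc1OC
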